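**Retrosynthetic overview**
1. The target, 7-(4,5-dimethoxy-2-methylnaphthalen-1-yl)-8-methoxy-1,3-dimethylisoquinoline, has one hindered biaryl bond, C7–C1'. Its two ortho neighbours, the oxygen on C8 of the isoquinoline benzo ring and the methyl carbon on C2' of the naphthalene, can be joined as an aryl ester C8–O–C(=O)–C2'; the route rests on this.
2. Endgame: C2'–CH3 from C2'–CH2Br from C2'–CH2OH, and C8–OMe from C8–OH; both groups arise by hydride opening of the six-membered biaryl lactone 17.
3. Key disconnection: C7–C1' of 17, made by intramolecular palladium-catalysed C–H arylation of bromo ester 16; 16 is split at the ester into acid 9 and isoquinolinol 14.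
4. Acid 9: Stobbe condensation of 1 with 2 and Friedel–Crafts closure build the second naphthalene ring (bromine as removable blocking group), then C1 bromination para to the naphthol. Isoquinolinol 14: aryne acyl-alkylation of 10 with 11 and ammonia condensation build the pyridine ring.
5. Ring order: naphthalene carbocycle (step 2), pyridine ring of the isoquinoline (step 7), temporary lactone ring (step 10, opened again in step 11).

Key step: step 10

Assumption: the target SMILES has no stereocentre and no descriptor for the C7–C1' axis, so the axis is formed without control and the target is delivered as the racemic pair of atropisomers.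

**Route**

Step 1
Reactants: 1 2-bromo-5-methoxybenzaldehyde; 2 diethyl succinate
Product: 3 (E)-4-(2-bromo-5-methoxyphenyl)-3-(ethoxycarbonyl)but-3-enoic acid
Conditions: NaOEt, EtOH, reflux; then aq. HCl
Reagents that add atoms: none
Why: Stobbe condensation, in which the succinate enolate adds to the aldehyde, the alkoxide lactonises and base-induced ring opening gives the alkylidene half-ester, mainly as the (E)-isomer with aryl cis to CH2CO2H as needed for the next ring closure.

Step 2
Reactants: 3 (E)-4-(2-bromo-5-methoxyphenyl)-3-(ethoxycarbonyl)but-3-enoic acid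
Product: 5 ethyl 8-bromo-4-hydroxy-5-methoxynaphthalene-2-carboxylate, via aryl acetate 4 (not isolated)
Conditions: Ac2O, NaOAc, reflux; evaporate; then K2CO3 (0.2 equiv), EtOH, rt
Reagents that add atoms: none
Why: The mixed anhydride of the half-ester acylates the arene intramolecularly (Friedel–Crafts-type Stobbe cyclisation) at the only free ortho position, next to methoxy, because bromine blocks the site para to methoxy, and the enol acetate so formed is removed by carbonate-catalysed ethanolysis that leaves the ethyl ester unchanged.

Step 3
Reactants: 5 ethyl 8-bromo-4-hydroxy-5-methoxynaphthalene-2-carboxylate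
Product: 6 ethyl 4-hydroxy-5-methoxynaphthalene-2-carboxylate
Conditions: H2 (1 atm), 10% Pd/C, NaOAc, EtOH, rt
Reagents that add atoms: none
Why: Catalytic hydrogenolysis of the aryl C–Br bond removes the blocking bromine, with NaOAc taking up HBr, while ester, naphthol and methyl ether are inert at ambient pressure.

Step 4
Reactants: 6 ethyl 4-hydroxy-5-methoxynaphthalene-2-carboxylate
Product: 7 ethyl 1-bromo-4-hydroxy-5-methoxynaphthalene-2-carboxylate
Conditions: NBS (1.0 equiv), MeCN, −20 to 0 °C
Reagents that add atoms: N-bromosuccinimide, O=C1CCC(=O)N1Br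
Why: Electrophilic aromatic bromination of the naphthol ring should go para to the free hydroxyl at the alpha position C1, since the hydroxyl-bearing ring is far more activated than the methoxy ring and one equivalent of NBS in a polar solvent at low temperature disfavours ortho (C3) and double bromination.

Step 5
Reactants: 7 ethyl 1-bromo-4-hydroxy-5-methoxynaphthalene-2-carboxylate
Product: 8 ethyl 1-bromo-4,5-dimethoxynaphthalene-2-carboxylate
Conditions: MeI, K2CO3, acetone, reflux
Reagents that add atoms: iodomethane, CI
Why: Williamson O-methylation of the naphthoxide, under which the aryl bromide and the ethyl ester are unaffected.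

Step 6
Reactants: 8 ethyl 1-bromo-4,5-dimethoxynaphthalene-2-carboxylate
Product: 9 1-bromo-4,5-dimethoxynaphthalene-2-carboxylic acid
Conditions: NaOH, EtOH/H2O, reflux; then aq. HCl
Reagents that add atoms: sodium hydroxide, [Na+].[OH-]
Why: Ester saponification by acyl-oxygen cleavage, for which the ortho bromine only demands heating.

Step 7
Reactants: 10 3-methoxy-2-(trimethylsilyl)phenyl trifluoromethanesulfonate; 11 acetylacetone
Product: 13 8-methoxy-1,3-dimethylisoquinoline, via diketone 12 (not isolated)
Conditions: CsF, MeCN, 80 °C; then aq. NH4OH, 60 °C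
Reagents that add atoms: ammonia, N
Why: Fluoride-induced elimination gives 3-methoxybenzyne, the acetylacetone enolate adds at the carbon meta to methoxy so that the aryl anion next to methoxy attacks the ketone and the four-membered alkoxide fragments (aryne acyl-alkylation, a C–C sigma-bond insertion), and the resulting 1,5-diketone condenses with ammonia to the pyridine ring, which places the oxygen at C8 beside the C1 methyl.

Step 8
Reactants: 13 8-methoxy-1,3-dimethylisoquinoline
Product: 14 1,3-dimethylisoquinolin-8-ol
Conditions: BBr3 (3 equiv), CH2Cl2, −78 °C to rt; then H2O, neutralise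
Reagents that add atoms: none
Why: Lewis-acid cleavage of the aryl methyl ether by bromide attack on the O-methyl group of the boron-complexed ether, with excess BBr3 because the ring nitrogen binds one equivalent.

Step 9
Reactants: 9 1-bromo-4,5-dimethoxynaphthalene-2-carboxylic acid; 14 1,3-dimethylisoquinolin-8-ol
Product: 16 1,3-dimethylisoquinolin-8-yl 1-bromo-4,5-dimethoxynaphthalene-2-carboxylate, via acid chloride 15 (not isolated)
Conditions: (COCl)2, DMF (cat.), CH2Cl2, 0 °C to rt; evaporate; then 14, Et3N, DMAP (cat.), CH2Cl2, rt
Reagents that add atoms: none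
Why: Acid chloride formation followed by DMAP-catalysed acylation of the phenol (nucleophilic acyl substitution), where the acylpyridinium intermediate overcomes the hindrance from the ortho bromine and the peri C1 methyl.

Step 10
Reactants: 16 1,3-dimethylisoquinolin-8-yl 1-bromo-4,5-dimethoxynaphthalene-2-carboxylate
Product: 17 biaryl lactone (C7–C1' bond, six-membered ring C8–O–C(=O)–C2'–C1'–C7)
Conditions: Pd(OAc)2 (10 mol%), PPh3 (20 mol%), NaOAc (2 equiv), DMA, 130 °C, degassed
Reagents that add atoms: none
Why: Zerovalent palladium, formed in the flask from Pd(OAc)2 and PPh3, inserts into the C1'–Br bond; the divalent arylpalladium acetate, held by the ester, palladates C7–H by acetate-assisted concerted metalation–deprotonation, and reductive elimination forms C7–C1'. The closest known reaction type is the intramolecular direct arylation of aryl 2-halobenzoates and 1-halo-2-naphthoates to benzo[c]chromen-6-one-type biaryl lactones. The six-membered lactone ring (C8, O, C=O, C2', C1', C7) is closed by this aryl–aryl bond through a seven-membered palladacycle. No stereocentre arises; the bridged axis is twisted but should invert freely, so the lactone is a single compound. The site selectivity needed (C7 and not C5 or the C1 methyl, intramolecular and not intermolecular) comes from the short tether, since only C7 is ortho to the C8 oxygen and only its arylation gives a six-membered ring, while the bridge lowers the steric cost of the hindered axis. The C1 and C3 methyl groups keep the ring nitrogen from binding palladium, and NaOAc is too weak a nucleophile to cleave the aryl ester.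

Step 11
Reactants: 17 biaryl lactone
Product: 18 7-[2-(hydroxymethyl)-4,5-dimethoxynaphthalen-1-yl]-1,3-dimethylisoquinolin-8-ol
Conditions: LiAlH4, THF, 0 °C; then H2O, aq. NaOH
Reagents that add atoms: none
Why: Hydride reduction of the activated aryl ester through the hydroxy aldehyde to the primary alcohol and the phenoxide is fast at 0 °C, where the 1,3-dimethyl-substituted isoquinoline ring does not add hydride, and the axis, now rotationally hindered, forms as the racemate.

Step 12
Reactants: 18 7-[2-(hydroxymethyl)-4,5-dimethoxynaphthalen-1-yl]-1,3-dimethylisoquinolin-8-ol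
Product: 19 [4,5-dimethoxy-1-(8-methoxy-1,3-dimethylisoquinolin-7-yl)naphthalen-2-yl]methanol
Conditions: MeI (1.1 equiv), K2CO3, acetone, rt
Reagents that add atoms: iodomethane, CI
Why: Chemoselective Williamson etherification, because K2CO3 deprotonates only the phenol and not the primary alcohol, and the phenoxide is a far better nucleophile toward the limited MeI than the nitrogen flanked by two methyl groups.

Step 13
Reactants: 19 [4,5-dimethoxy-1-(8-methoxy-1,3-dimethylisoquinolin-7-yl)naphthalen-2-yl]methanol
Product: 20 7-[2-(bromomethyl)-4,5-dimethoxynaphthalen-1-yl]-8-methoxy-1,3-dimethylisoquinoline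
Conditions: CBr4, PPh3, CH2Cl2, 0 °C; short silica filtration, used at once
Reagents that add atoms: carbon tetrabromide, BrC(Br)(Br)Br
Why: Appel reaction, in which the alkoxyphosphonium ion of the primary benzylic alcohol is displaced by bromide under neutral conditions that leave the aryl ethers and the heteroarene untouched.

Step 14
Reactants: 20 7-[2-(bromomethyl)-4,5-dimethoxynaphthalen-1-yl]-8-methoxy-1,3-dimethylisoquinoline
Product: 21 7-(4,5-dimethoxy-2-methylnaphthalen-1-yl)-8-methoxy-1,3-dimethylisoquinoline
Conditions: NaBH4, DMSO, rt
Reagents that add atoms: none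
Why: SN2 displacement of the primary benzylic bromide by borohydride hydride in a dipolar aprotic solvent gives the C2' methyl group, and NaBH4 does not reduce the neutral isoquinoline or the aryl ethers.

**Compound list**
1 | 2-bromo-5-methoxybenzaldehyde | COc1ccc(Br)c(C=O)c1 | starting material
2 | diethyl succinate | CCOC(=O)CCC(=O)OCC | starting material
3 | (E)-4-(2-bromo-5-methoxyphenyl)-3-(ethoxycarbonyl)but-3-enoic acid | CCOC(=O)/C(=C/c1cc(OC)ccc1Br)CC(=O)O | intermediate
4 | ethyl 4-acetoxy-8-bromo-5-methoxynaphthalene-2-carboxylate (aryl acetate) | CCOC(=O)c1cc(OC(C)=O)c2c(OC)ccc(Br)c2c1 | intermediate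
5 | ethyl 8-bromo-4-hydroxy-5-methoxynaphthalene-2-carboxylate | CCOC(=O)c1cc(O)c2c(OC)ccc(Br)c2c1 | intermediate
6 | ethyl 4-hydroxy-5-methoxynaphthalene-2-carboxylate | CCOC(=O)c1cc(O)c2c(OC)cccc2c1 | intermediate
7 | ethyl 1-bromo-4-hydroxy-5-methoxynaphthalene-2-carboxylate | CCOC(=O)c1cc(O)c2c(OC)cccc2c1Br | intermediate
8 | ethyl 1-bromo-4,5-dimethoxynaphthalene-2-carboxylate | CCOC(=O)c1cc(OC)c2c(OC)cccc2c1Br | intermediate
9 | 1-bromo-4,5-dimethoxynaphthalene-2-carboxylic acid | OC(=O)c1cc(OC)c2c(OC)cccc2c1Br | intermediate
10 | 3-methoxy-2-(trimethylsilyl)phenyl trifluoromethanesulfonate | COc1cccc(OS(=O)(=O)C(F)(F)F)c1[Si](C)(C)C | starting material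
11 | acetylacetone | CC(=O)CC(C)=O | starting material
12 | 1-(2-acetyl-3-methoxyphenyl)propan-2-one (diketone) | COc1cccc(CC(C)=O)c1C(C)=O | intermediate
13 | 8-methoxy-1,3-dimethylisoquinoline | COc1cccc2cc(C)nc(C)c12 | intermediate
14 | 1,3-dimethylisoquinolin-8-ol | Cc1cc2cccc(O)c2c(C)n1 | intermediate
15 | 1-bromo-4,5-dimethoxynaphthalene-2-carbonyl chloride (acid chloride) | COc1cc(C(=O)Cl)c(Br)c2cccc(OC)c12 | intermediate
16 | 1,3-dimethylisoquinolin-8-yl 1-bromo-4,5-dimethoxynaphthalene-2-carboxylate | Cc1cc2cccc(OC(=O)c3cc(OC)c4c(OC)cccc4c3Br)c2c(C)n1 | intermediate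
17 | biaryl lactone: isoquinoline C7 bonded to naphthalene C1', bridged C8–O–C(=O)–C2', with 1,3-dimethyl and 4',5'-dimethoxy groups | O=C1Oc2c(ccc3cc(C)nc(C)c23)-c2c1cc(OC)c1c(OC)cccc21 | intermediate
18 | 7-[2-(hydroxymethyl)-4,5-dimethoxynaphthalen-1-yl]-1,3-dimethylisoquinolin-8-ol (racemic axis) | Cc1cc2ccc(-c3c(CO)cc(OC)c4c(OC)cccc34)c(O)c2c(C)n1 | intermediate
19 | [4,5-dimethoxy-1-(8-methoxy-1,3-dimethylisoquinolin-7-yl)naphthalen-2-yl]methanol (racemic axis) | COc1c(-c2c(CO)cc(OC)c3c(OC)cccc23)ccc2cc(C)nc(C)c12 | intermediate
20 | 7-[2-(bromomethyl)-4,5-dimethoxynaphthalen-1-yl]-8-methoxy-1,3-dimethylisoquinoline (racemic axis) | COc1c(-c2c(CBr)cc(OC)c3c(OC)cccc23)ccc2cc(C)nc(C)c12 | intermediate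
21 | 7-(4,5-dimethoxy-2-methylnaphthalen-1-yl)-8-methoxy-1,3-dimethylisoquinoline (racemic axis) | COc1c(-c2c(C)cc(OC)c3c(OC)cccc23)ccc2cc(C)nc(C)c12 | target

**Step count**
Total: 14 steps. Longest linear sequence: 12 steps (steps 1–6, then 9–14); the isoquinolinol branch (steps 7–8) joins at step 9.

**Steps most likely to fail**

Step 10 (key step). After insertion of palladium into the C1'–Br bond, protodebromination or slow C7–H palladation (ester conformation, residual binding of the catalyst to nitrogen) may outrun ring closure. The fallback removes the C–H cleavage by placing a halogen on both carbons. It sets out from 14: amine-catalysed ortho-bromination (NBS, iPr2NH cat., CH2Cl2, 0 °C) should give 7-bromo-1,3-dimethylisoquinolin-8-ol F1. Acylation of F1 with acid chloride 15 (Et3N, DMAP, CH2Cl2) gives 7-bromo-1,3-dimethylisoquinolin-8-yl 1-bromo-4,5-dimethoxynaphthalene-2-carboxylate F2. Intramolecular reductive aryl–aryl coupling of the two C–Br bonds with zerovalent nickel (Ni(cod)2, 2,2'-bipyridine, DMF, 60 °C) then closes the same ring, and the route is rejoined at lactone 17.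

Step 7. The diketone enolate may undergo simple C- or O-arylation without acyl transfer, or the 1,5-diketone may self-condense by aldol reaction before ammonia captures it. The fallback uses the beta-ketoester variant of the acyl-alkylation and installs the C3 methyl by cross-coupling. It sets out from 10: reaction with methyl acetoacetate (CsF, MeCN, 80 °C) gives methyl 2-(2-acetyl-3-methoxyphenyl)acetate F3, which on addition of aqueous NH4OH condenses to 8-methoxy-1-methylisoquinolin-3-ol F4. O-Sulfonylation (Tf2O, pyridine, CH2Cl2, 0 °C) gives 8-methoxy-1-methylisoquinolin-3-yl trifluoromethanesulfonate F5. Suzuki methylation (trimethylboroxine, Pd(PPh3)4, K2CO3, dioxane, 100 °C) returns to the route at 13.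

Step 13. The benzylic bromide may be lost by intermolecular alkylation of the isoquinoline nitrogen or by phosphonium salt formation with PPh3 before it can be reduced. The fallback avoids any benzylic electrophile and replaces steps 13 and 14. It sets out from 19: oxidation with MnO2 (CH2Cl2, rt) gives 4,5-dimethoxy-1-(8-methoxy-1,3-dimethylisoquinolin-7-yl)naphthalene-2-carbaldehyde F6. Wolff–Kishner reduction (N2H4·H2O, KOH, diethylene glycol, 130 then 195 °C) proceeds through the hydrazone of this aldehyde F7 and loses dinitrogen to give the methyl compound, rejoining the route at target 21.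

**Further compounds**
F1 | step 10 | 7-bromo-1,3-dimethylisoquinolin-8-ol | Cc1cc2ccc(Br)c(O)c2c(C)n1
F2 | step 10 | 7-bromo-1,3-dimethylisoquinolin-8-yl 1-bromo-4,5-dimethoxynaphthalene-2-carboxylate | Cc1cc2ccc(Br)c(OC(=O)c3cc(OC)c4c(OC)cccc4c3Br)c2c(C)n1
F3 | step 7 | methyl 2-(2-acetyl-3-methoxyphenyl)acetate | COC(=O)Cc1cccc(OC)c1C(C)=O
F4 | step 7 | 8-methoxy-1-methylisoquinolin-3-ol | COc1cccc2cc(O)nc(C)c12
F5 | step 7 | 8-methoxy-1-methylisoquinolin-3-yl trifluoromethanesulfonate | COc1cccc2cc(OS(=O)(=O)C(F)(F)F)nc(C)c12
F6 | step 13 | 4,5-dimethoxy-1-(8-methoxy-1,3-dimethylisoquinolin-7-yl)naphthalene-2-carbaldehyde | COc1c(-c2c(C=O)cc(OC)c3c(OC)cccc23)ccc2cc(C)nc(C)c12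
F7 | step 13 | (E)-hydrazone of 4,5-dimethoxy-1-(8-methoxy-1,3-dimethylisoquinolin-7-yl)naphthalene-2-carbaldehyde | COc1c(-c2c(/C=N/N)cc(OC)c3c(OC)cccc23)ccc2cc(C)nc(C)c12
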